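**Strategy.** The tetralin (C1 aryl-bearing CH, C2/C3 the CH2O-bearing carbons, C4 the CH2) is cut at C2–C3 and at the bond from C1 to ring C. One Lewis-acid operation joins a ring A fragment to 2,6-dimethoxyphenol. The β-carbon of an (E)-styrene opens an (R)-oxirane at its internal carbon (C3, with inversion; the oxirane CH2O becomes the C3 hydroxymethyl) and ring B closes. The resulting C1 cation, stabilised by the C8 (ortho) and C6 (para) methoxy groups of ring A, is arylated at C4 of the phenol, para to its OH. The precursor is a benzene ring carrying, ortho to each other, an (R)-oxiranylmethyl arm and an (E)-3-benzyloxypropenyl arm, with the ring A phenol as its benzyl ether.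

Key step: step 7

Remark on numbering and configuration: ring A carbons are C5 (H), C6 (OMe), C7 (O) and C8 (OMe); ring B is the saturated ring, ring C the pendant aryl. The target is taken as the (1S,2R,3R) isomer encoded by the SMILES (1,2-trans, 2,3-trans). Because the oxirane carbon is inverted in the key step, the (R)-oxirane is the required series. It is reached from (R)-epichlorohydrin without ever breaking the C–O bond at the stereocentre.

Design notes:
- The ring bromine is introduced before the oxirane is closed, so the oxirane never meets the electrophile.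
- Both oxygen caps are benzyl ethers, which leave together in the last step. An ester on the allylic oxygen is avoided because its carbonyl oxygen would capture the C1 cation.
- 2,6-Dimethoxyphenol is used unprotected. Its two methoxy groups activate C3/C5, so para attack is not automatic; only the free, in-plane OH directs the cation to C4.

**Step 1**
Reactants: 1 4-bromo-2,6-dimethoxyphenol
Product: 2 2-(benzyloxy)-5-bromo-1,3-dimethoxybenzene
Conditions: BnBr, K2CO3, DMF, 60 °C
Reagents that add atoms: benzyl bromide, BrCc1ccccc1
Why: Williamson ether synthesis, in which the phenoxide of 1 displaces bromide from the benzylic halide and no stereocentre is involved.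

**Step 2**
Reactants: 2 2-(benzyloxy)-5-bromo-1,3-dimethoxybenzene; 3 (R)-epichlorohydrin
Product: 5 (R)-1-[4-(benzyloxy)-3,5-dimethoxyphenyl]-3-chloropropan-2-ol, via arylmagnesium bromide 4 (not isolated)
Conditions: Mg, THF, 40 °C; then CuI (10 mol %), 3 (1.2 equiv), THF, −40 → 0 °C
Reagents that add atoms: none
Why: Copper-catalysed Grignard opening of an epoxide, in which the aryl group adds to the unsubstituted oxirane carbon of 3, the C–O bond at the stereocentre is untouched and the chlorohydrin keeps the R configuration.

**Step 3**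
Reactants: 5 (R)-1-[4-(benzyloxy)-3,5-dimethoxyphenyl]-3-chloropropan-2-ol
Product: 6 (R)-1-[4-(benzyloxy)-2-bromo-3,5-dimethoxyphenyl]-3-chloropropan-2-ol
Conditions: NBS (1.0 equiv), MeCN, 0 °C → rt
Reagents that add atoms: N-bromosuccinimide, O=C1CCC(=O)N1Br
Why: Electrophilic aromatic bromination, for which the two open ring positions are equivalent (each ortho to one methoxy group and para to the other) and the first bromine slows a second substitution.

**Step 4**
Reactants: 6 (R)-1-[4-(benzyloxy)-2-bromo-3,5-dimethoxyphenyl]-3-chloropropan-2-ol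
Product: 7 (R)-2-[4-(benzyloxy)-2-bromo-3,5-dimethoxybenzyl]oxirane
Conditions: K2CO3, MeOH, rt
Reagents that add atoms: none
Why: Intramolecular Williamson closure (3-exo-tet) of the chlorohydrin, in which the alkoxide displaces the primary chloride while the stereocentre is not a reacting centre and stays R.

**Step 5**
Reactants: 8 benzyl propargyl ether
Product: 9 2-[(E)-3-(benzyloxy)prop-1-en-1-yl]-4,4,5,5-tetramethyl-1,3,2-dioxaborolane
Conditions: pinacolborane (1.1 equiv), Cp2Zr(H)Cl (5 mol %), Et3N (10 mol %), neat, 60 °C
Reagents that add atoms: pinacolborane, CC1(C)OBOC1(C)C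
Why: Zirconium-catalysed hydroboration of a terminal alkyne, in which syn addition of H–B with boron at the terminal carbon fixes the E geometry.

**Step 6**
Reactants: 7 (R)-2-[4-(benzyloxy)-2-bromo-3,5-dimethoxybenzyl]oxirane; 9 2-[(E)-3-(benzyloxy)prop-1-en-1-yl]-4,4,5,5-tetramethyl-1,3,2-dioxaborolane
Product: 10 (R)-2-{4-(benzyloxy)-2-[(E)-3-(benzyloxy)prop-1-en-1-yl]-3,5-dimethoxybenzyl}oxirane
Conditions: Pd(OAc)2 (5 mol %), SPhos (10 mol %), K3PO4, THF/H2O (10:1), 60 °C
Reagents that add atoms: none
Why: Suzuki–Miyaura coupling, which retains the alkene geometry, tolerates the doubly ortho-substituted electron-rich aryl bromide with the SPhos-ligated palladium catalyst, and uses a phosphate base mild enough to leave the alkyl oxirane and its stereocentre intact.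

**Step 7**
Reactants: 10 (R)-2-{4-(benzyloxy)-2-[(E)-3-(benzyloxy)prop-1-en-1-yl]-3,5-dimethoxybenzyl}oxirane; 11 2,6-dimethoxyphenol
Product: 13 (1S,2R,3R)-7-(benzyloxy)-2-[(benzyloxy)methyl]-1-(4-hydroxy-3,5-dimethoxyphenyl)-3-(hydroxymethyl)-6,8-dimethoxytetralin, via benzylic cation 12 (not isolated)
Conditions: 11 (5 equiv), BF3·OEt2 (30 mol %), CH2Cl2, −78 → −20 °C, slow addition of 10
Reagents that add atoms: none
Why: Proposed new method: BF3 activates the oxirane of 10, the β-carbon of the (E)-styrene attacks the internal oxirane carbon anti to the departing oxygen (inversion, so the R oxirane becomes 3R and its CH2O–BF3 arm the future C3 hydroxymethyl), and the C1 cation 12, held coplanar with ring A by the new ring and stabilised by the C8 (ortho) and C6 (para) methoxy groups, is arylated by C4 of 11, after which proton loss and proton transfer to the alkoxide release BF3. The closest known reaction types are Lewis-acid epoxide–olefin cyclisations of the polyene type and Prins/Friedel–Crafts sequences in which a tetralin benzylic cation is trapped by an external electron-rich arene. Ring B closes in a six-membered mode that is exo with respect to the breaking oxirane C–O bond and endo with respect to the alkene; attack on the oxirane CH2 would need a seven-membered ring and attack by the α-carbon would leave a cation without benzylic stabilisation. C2 is controlled by the (E)-geometry together with a chair-like transition state in which the oxirane CH2 points away from ring A, so that both CH2O arms end equatorial and 2,3-trans. C1 is controlled by 1,2-induction, the arene adding to the planar cation anti to the neighbouring C2 CH2OBn arm to give the 1,2-trans product, the usual sense for 2-substituted tetralin-1-yl cations. The step needs the internal alkene to outrun opening of the oxirane by 11 and needs C4 arylation of 11 to win over O-attack and attack at C3: the six-membered tether, low temperature, slow addition of 10 into an excess of 11 and the free in-plane OH of 11 secure this, and benzylic ethers formed by O-capture (by 11 or by the C3 CH2O arm) should re-ionise under the Lewis acid and drain to the C-aryl product.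

**Step 8**
Reactants: 13 (1S,2R,3R)-7-(benzyloxy)-2-[(benzyloxy)methyl]-1-(4-hydroxy-3,5-dimethoxyphenyl)-3-(hydroxymethyl)-6,8-dimethoxytetralin
Product: 14 lyoniresinol, (1S,2R,3R)-1-(4-hydroxy-3,5-dimethoxyphenyl)-2,3-bis(hydroxymethyl)-6,8-dimethoxytetralin-7-ol
Conditions: H2 (1 atm), Pd(OH)2/C, MeOH/EtOAc, rt
Reagents that add atoms: none
Why: Catalytic hydrogenolysis of one aryl benzyl ether and one primary alkyl benzyl ether, with no other reducible group present and none of the three stereocentres touched.

**Compound list**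

1 | 4-bromo-2,6-dimethoxyphenol | COc1cc(Br)cc(OC)c1O | starting material
2 | 2-(benzyloxy)-5-bromo-1,3-dimethoxybenzene | COc1cc(Br)cc(OC)c1OCc1ccccc1 | intermediate
3 | (R)-epichlorohydrin | ClC[C@H]1CO1 | starting material
4 | [4-(benzyloxy)-3,5-dimethoxyphenyl]magnesium bromide | COc1cc([Mg]Br)cc(OC)c1OCc1ccccc1 | intermediate
5 | (R)-1-[4-(benzyloxy)-3,5-dimethoxyphenyl]-3-chloropropan-2-ol | ClC[C@H](O)Cc1cc(OC)c(OCc2ccccc2)c(OC)c1 | intermediate
6 | (R)-1-[4-(benzyloxy)-2-bromo-3,5-dimethoxyphenyl]-3-chloropropan-2-ol | ClC[C@H](O)Cc1cc(OC)c(OCc2ccccc2)c(OC)c1Br | intermediate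
7 | (R)-2-[4-(benzyloxy)-2-bromo-3,5-dimethoxybenzyl]oxirane | COc1cc(C[C@@H]2CO2)c(Br)c(OC)c1OCc1ccccc1 | intermediate
8 | benzyl propargyl ether | C#CCOCc1ccccc1 | starting material
9 | 2-[(E)-3-(benzyloxy)prop-1-en-1-yl]-4,4,5,5-tetramethyl-1,3,2-dioxaborolane | CC1(C)OB(/C=C/COCc2ccccc2)OC1(C)C | intermediate
10 | (R)-2-{4-(benzyloxy)-2-[(E)-3-(benzyloxy)prop-1-en-1-yl]-3,5-dimethoxybenzyl}oxirane | c1ccccc1COC/C=C/c1c(C[C@@H]2CO2)cc(OC)c(OCc2ccccc2)c1OC | intermediate
11 | 2,6-dimethoxyphenol | COc1cccc(OC)c1O | starting material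
12 | (2R,3R)-7-(benzyloxy)-2-[(benzyloxy)methyl]-6,8-dimethoxy-3-{[(trifluoroboranuidyl)oxy]methyl}tetralin-1-ylium (zwitterion, 2,3-trans) | [CH+]1c2c(cc(OC)c(OCc3ccccc3)c2OC)C[C@@H](CO[B-](F)(F)F)[C@@H]1COCc1ccccc1 | intermediate
13 | (1S,2R,3R)-7-(benzyloxy)-2-[(benzyloxy)methyl]-1-(4-hydroxy-3,5-dimethoxyphenyl)-3-(hydroxymethyl)-6,8-dimethoxytetralin (1,2-trans, 2,3-trans) | COc1cc([C@H]2c3c(cc(OC)c(OCc4ccccc4)c3OC)C[C@@H](CO)[C@@H]2COCc2ccccc2)cc(OC)c1O | intermediate
14 | lyoniresinol, (1S,2R,3R) isomer; systematic name (6R,7R,8S)-8-(4-hydroxy-3,5-dimethoxyphenyl)-6,7-bis(hydroxymethyl)-1,3-dimethoxy-5,6,7,8-tetrahydronaphthalen-2-ol | COc1cc([C@H]2c3c(cc(OC)c(O)c3OC)C[C@@H](CO)[C@@H]2CO)cc(OC)c1O | target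

**Step count.** Total: 8 steps. Longest linear sequence: 7 steps (steps 1, 2, 3, 4, 6, 7, 8); step 5 is the side branch.

**Steps most likely to fail**

1. Step 7 (proposed new method).
- What may go wrong: the phenol opens the activated oxirane before the alkene engages; the cation is captured with poor facial selectivity at C1 or at C3 of the phenol; the nucleophilic C5 position of ring A of a second molecule competes and gives oligomers.
- Fallback (known chemistry; sets out from 3 and 4, returns at 14): (R)-epichlorohydrin 3 is condensed with diethyl malonate (NaOEt, EtOH, reflux) to ethyl (1S,5R)-2-oxo-3-oxabicyclo[3.1.0]hexane-1-carboxylate F1. CuI-catalysed homoconjugate addition of the Grignard reagent 4 to the doubly activated cyclopropane should give ethyl (4R)-4-[4-(benzyloxy)-3,5-dimethoxybenzyl]-2-oxotetrahydrofuran-3-carboxylate F2. Krapcho dealkoxycarbonylation (LiCl, wet DMSO, 140 °C) should give (R)-4-[4-(benzyloxy)-3,5-dimethoxybenzyl]dihydrofuran-2(3H)-one F3. Aldol addition of its lithium enolate (LiN(SiMe3)2, THF, −78 °C) to commercial 4-(benzyloxy)-3,5-dimethoxybenzaldehyde (COc1cc(C=O)cc(OC)c1OCc1ccccc1), anti to the benzyl group, should give the 3,4-trans carbinol (3S,4R)-3-{[4-(benzyloxy)-3,5-dimethoxyphenyl](hydroxy)methyl}-4-[4-(benzyloxy)-3,5-dimethoxybenzyl]dihydrofuran-2(3H)-one F4 as carbinol epimers. TFA in CH2Cl2 ionises the carbinol and ring A closes onto the cation (intramolecular Friedel–Crafts) to the all-trans aryltetralin lactone F5. LiAlH4 in THF opens the lactone to the bis-O-benzyl diol F6, and hydrogenolysis under the conditions of step 8 should give 14. Here C3 comes from 3 with the same sense, C2 from the anti aldol and C1 from the cyclisation.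

2. Step 6.
- What may go wrong: slow oxidative addition into the crowded, electron-rich C–Br bond, protodeboronation of 9, or opening of the oxirane by warm aqueous base.
- Fallback (sets out from 8 and 7, returns at 10): radical hydrostannation of 8 (Bu3SnH, AIBN, 80 °C; the E isomer favoured after equilibration is purified) gives (E)-tributyl[3-(benzyloxy)prop-1-en-1-yl]stannane F7. Base-free Stille coupling of 7 with it (Pd(P(t-Bu)3)2, dioxane, 80 °C) should give 10 with retention of geometry and without exposing the oxirane to base or water.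

3. Step 2.
- What may go wrong: part of the Grignard reagent displaces chloride directly, which leads into the enantiomeric oxirane series and erodes enantiomeric purity; or the magnesium alkoxide closes early and the oxirane so formed takes up a second aryl group.
- Fallback (sets out from 2, returns at 5): bromine–lithium exchange on 2 (n-BuLi, THF, −78 °C) gives [4-(benzyloxy)-3,5-dimethoxyphenyl]lithium F8. This opens 3 at the oxirane CH2 under BF3·OEt2 activation at −78 °C, where chloride is not displaced and the boron-bound alkoxide cannot close, to give 5 after aqueous work-up.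

**Further compounds**

F1 | step 7 | ethyl (1S,5R)-2-oxo-3-oxabicyclo[3.1.0]hexane-1-carboxylate | O=C1OC[C@@H]2C[C@]12C(=O)OCC
F2 | step 7 | ethyl (4R)-4-[4-(benzyloxy)-3,5-dimethoxybenzyl]-2-oxotetrahydrofuran-3-carboxylate (C3 epimers) | CCOC(=O)C1[C@@H](Cc2cc(OC)c(OCc3ccccc3)c(OC)c2)COC1=O
F3 | step 7 | (R)-4-[4-(benzyloxy)-3,5-dimethoxybenzyl]dihydrofuran-2(3H)-one | O=C1C[C@@H](Cc2cc(OC)c(OCc3ccccc3)c(OC)c2)CO1
F4 | step 7 | (3S,4R)-3-{[4-(benzyloxy)-3,5-dimethoxyphenyl](hydroxy)methyl}-4-[4-(benzyloxy)-3,5-dimethoxybenzyl]dihydrofuran-2(3H)-one (3,4-trans, carbinol epimers) | O=C1OC[C@H](Cc2cc(OC)c(OCc3ccccc3)c(OC)c2)[C@H]1C(O)c1cc(OC)c(OCc2ccccc2)c(OC)c1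
F5 | step 7 | all-trans aryltetralin lactone, 7-(benzyloxy)-1-[4-(benzyloxy)-3,5-dimethoxyphenyl]-6,8-dimethoxytetralin with C2 carbonyl and C3 CH2O joined as a γ-lactone | COc1cc([C@H]2c3c(cc(OC)c(OCc4ccccc4)c3OC)C[C@H]3COC(=O)[C@H]23)cc(OC)c1OCc1ccccc1
F6 | step 7 | (1S,2R,3R)-7-(benzyloxy)-1-[4-(benzyloxy)-3,5-dimethoxyphenyl]-2,3-bis(hydroxymethyl)-6,8-dimethoxytetralin | COc1cc([C@H]2c3c(cc(OC)c(OCc4ccccc4)c3OC)C[C@@H](CO)[C@@H]2CO)cc(OC)c1OCc1ccccc1
F7 | step 6 | (E)-tributyl[3-(benzyloxy)prop-1-en-1-yl]stannane | CCCC[Sn](CCCC)(CCCC)/C=C/COCc1ccccc1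
F8 | step 2 | [4-(benzyloxy)-3,5-dimethoxyphenyl]lithium | [Li]c1cc(OC)c(OCc2ccccc2)c(OC)c1
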